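Late in the ash run Z was falling while D still climbed: between 40.0 h and 50.0 h, Z went from 5% to 4% and D from 39% to 42%. The share of Z in Z plus D therefore sank with the clock, and I wanted to know what it was tied to.

| setting | ash | maple | epsilon | beta | delta | gamma | eta |
|---|---|---|---|---|---|---|---|
| L | 0.10 M | 0.10 M | 0.10 M | 0.10 M (fed, over 8.0 h) | 0.10 M | 0.10 M (fed, over 30 h) | 0.10 M |
| E | 0.11 M | 0.055 M | 0.110 M | 0.110 M | 0.110 M (fed, over 30 h) | 0.110 M | 0.110 M (fed, over 30 h) |
| G | 0.10 M | 0.10 M | 0.100 M | 0.100 M | 0.100 M | 0.100 M | 0.100 M |
| temperature | 40 °C | 40 °C | 40 °C | 40 °C | 40 °C | 40 °C |  |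
| remark | run made earlier | run made earlier | everything together at the start | all else is in the flask from the start; the feed brings no volume worth counting | all else is in the flask from the start; the feed brings no volume worth counting | all else is in the flask from the start; the feed brings no volume worth counting | the addition at 10 °C, then warmed to 40 °C; the feed brings no volume worth counting |
| time |  |  | 2.0 d | 2.0 d | 2.0 d | 2.0 d | 2.0 d |

| run | time / h | Z / % | D / % |
|---|---|---|---|
| ash | 12.0 | 11 | 24 |
| ash | 25.0 | 7 | 33 |
| ash | 40.0 | 5 | 39 |
| ash | 50.0 | 4 | 42 |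
| maple | 0.833 | 6 | 0 |
| maple | 2.00 | 7 | 2 |
| maple | 4.00 | 10 | 3 |
| maple | 10.0 | 8 | 6 |

(readings scatter by 1.5 percentage points)

- which flask leads in share of Z in Z plus D ("all alike" within 1.5 percentage points) (epsilon / beta / delta / gamma / eta / all alike)
- share of Z in Z plus D at the end, epsilon
- share of Z in Z plus D at the end, beta
- share of Z in Z plus D at the end, delta
- share of Z in Z plus D at the end, gamma
- share of Z in Z plus D at the end, eta

- the earlier runs do not show what temperature does; that part of a forecast is a guess

I saw two time scales in the readings. In the maple run Z read 6% at 0.833 h with D at 0%, whereas D in the ash run was still growing after tens of hours. So as a working assumption, to be tried on the readings, I treated L + E ⇌ Z as a loop held near its balance while D formed, a pre-equilibrium. A reversible step held at balance at one temperature keeps Z over the product of its two parents constant. For L left I subtracted Z and D from the charge. For E unspent I subtracted one E per Z and two per D, one to make the Z and one to carry it on. I called the ratio of Z to L left times E unspent the holding ratio, and the ash reading at 12.0 h gave 3.32 M⁻¹. The reading at 50.0 h gave 3.37 M⁻¹, though its Z carries a scatter of 1.5 percentage points. Counting one E per D, the same readings gave 2.26 M⁻¹ and 1.16 M⁻¹, so I kept two.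

At these charges the ratio makes Z a quadratic in D, and the share follows from D at the end. For epsilon, taking the D read at 50.0 h as close to the asked 2.0 d, I reckoned Z at 3.95% and a share of 8.60%. The D read at 25.0 h put through the same formula gave a share of 18.1%. So I ranked the flasks by how far each held D back, and for the cold addition I had no reading.

The forecast gave epsilon 9%, beta 10%, delta 15%, gamma 12% and eta 22%, with eta leading. Its ground was “Z therefore tracks free E and fades as E is used, while D only accumulates”.

The flasks gave epsilon 10.2%, beta 11.2%, delta 16.7%, gamma 14.5% and eta 23.2%, with eta leading, so the forecast held within its tolerance.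

    L → J (k = 5.30 × 10⁻⁸ s⁻¹, Ea = 113 kJ mol⁻¹)
    E + Z → D (k = 0.00100 M⁻¹ s⁻¹, Ea = 64.0 kJ mol⁻¹)
    G + E ⇌ Q (K = 9.90 M⁻¹, k = 0.00160 M⁻¹ s⁻¹, Ea = 67.0 kJ mol⁻¹, ΔH = −35.0 kJ mol⁻¹)
    L + E ⇌ Z (K = 8.20 M⁻¹, k = 5.60 × 10⁻⁴ M⁻¹ s⁻¹, Ea = 63.0 kJ mol⁻¹, ΔH = 8.00 kJ mol⁻¹)
    (constants at 40 °C)

The E of my budget was free E plus Q. For eta, the holding ratio with its D of 30.3% gave Z of 8.37%, below the 9.13% that stood there. Striking out the return of Z to L and E cut the gap between eta and epsilon from 13 points to 6 points, so that step carries part of the gap. For the neighbour of epsilon with 0.040 M of L and D at 70.4%, the ratio gave Z of 4.34% and a share of 5.81%. The computed flask gave Z of 4.42% and a share of 5.91%.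

(All runs come from a simulation on assumed constants.)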